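**Retrosynthetic overview**

1. Numbering: lactone O1, C2 (C=O), C3 (methyl), C4 (enol C–OH), C5; side chain C6 to C18, furan ring on C18. The plan rests on C5: it carries O1, the acyl carbon C4 and the methylene C6 in the same array as C2 of (R)-malic acid (OH, CO2H, CH2CO2H), and C6 is bonded to the sp2 carbon C7 of the E-trisubstituted C7=C8 olefin.
2. C6–C7 is cut. An sp3 radical at C6, released from the N-hydroxyphthalimide ester of malic acid acetonide, is joined to the complete C7–C18 E-alkenyl iodide by nickel-electrocatalytic decarboxylative alkenylation.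
3. The iodide is cut at C13=C14 (Julia–Kocienski) into a C7–C13 iodo-enal from geranyl acetate (2-alkyne hydrozirconation/iodination) and a C14–C18 phenyltetrazolyl (PT) sulfone. An auxiliary-controlled allylation sets C15 and a B-alkyl Suzuki coupling brings in the furan ring from 3-bromofuran.
4. Ring order: the furan ring is bought. The tetronic acid ring (O1–C2–C3–C4–C5) is the only ring made; it is closed last at C3–C4 by Dieckmann condensation after methanolysis of the dioxolanone and O-propionylation.

Key step: step 15

Remarks on the chemistry: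
- (R)-Malic acid and the (R)-benzyl propionyl oxazolidinone are taken as commercial.
- The oxirane carbon made in step 1 is racemic and is excised in step 2.
- In the SMILES, cyclopentadienyl ligands on zirconium are drawn as σ-bonded C5H5 rings and alkali-metal intermediates with covalent metal bonds.

**Route**

Step 1
Reactants: 1 geranyl acetate
Product: 2 (2E)-5-(3,3-dimethyloxiran-2-yl)-3-methylpent-2-en-1-yl acetate
Conditions: mCPBA (1.05 equiv), NaHCO3, CH2Cl2, 0 °C
Reagents that add atoms: mCPBA (OOC(=O)c1cccc(Cl)c1)
Why: Prilezhaev epoxidation should take the electron-rich terminal trisubstituted olefin selectively, because the other olefin is deactivated by the allylic acetate; the new oxirane stereocentre is racemic and is removed in step 2.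

Step 2
Reactants: 2 (2E)-5-(3,3-dimethyloxiran-2-yl)-3-methylpent-2-en-1-yl acetate
Product: 4 (2E)-3-methyl-6-oxohex-2-en-1-yl acetate, via diol 3 (not isolated)
Conditions: H5IO6 (1.2 equiv), THF/Et2O, 0 °C to rt
Reagents that add atoms: none
Why: Acid-mediated hydrolysis of the epoxide at its tertiary carbon followed by periodate glycol cleavage excises the isopropylidene end as acetone and leaves the aldehyde carbon that becomes C8, the aldehyde oxygen being the former oxirane oxygen, without touching the allylic acetate or the E olefin.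

Step 3
Reactants: 4 (2E)-3-methyl-6-oxohex-2-en-1-yl acetate
Product: 6 (2E)-3-methylhept-2-en-6-yn-1-ol, via alkyne acetate 5 (not isolated)
Conditions: dimethyl (1-diazo-2-oxopropyl)phosphonate (1.3 equiv), K2CO3 (3 equiv), MeOH, 0 °C to rt
Reagents that add atoms: dimethyl (1-diazo-2-oxopropyl)phosphonate (COP(=O)(OC)C(=[N+]=[N-])C(C)=O)
Why: Ohira–Bestmann (Seyferth–Gilbert) homologation converts the aldehyde into the terminal alkyne through an alkylidene carbene 1,2-shift, and the same K2CO3/MeOH medium transesterifies the allylic acetate to the free alcohol.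

Step 4
Reactants: 6 (2E)-3-methylhept-2-en-6-yn-1-ol
Product: 8 (2E)-3-methyloct-2-en-6-yn-1-ol, via dilithium salt 7 (not isolated)
Conditions: n-BuLi (2.1 equiv), THF, −78 to −20 °C; MeI (1.05 equiv), −78 °C to rt
Reagents that add atoms: iodomethane (CI)
Why: In the alkoxide–acetylide dianion the acetylide carbon is far more nucleophilic toward one equivalent of MeI in THF than the lithium alkoxide, so C-methylation should give the 2-alkyne that carries C7 and its methyl group.

Step 5
Reactants: 8 (2E)-3-methyloct-2-en-6-yn-1-ol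
Product: 10 (2E,6E)-7-iodo-3-methylocta-2,6-dien-1-ol, via alkenyl-ZrCp2Cl species 9 (not isolated)
Conditions: Cp2Zr(H)Cl (3 equiv), THF, 50 °C, dark; then I2, THF, 0 °C
Reagents that add atoms: iodine ([I][I])
Why: Syn hydrozirconation of the 2-alkyne under equilibrating conditions (excess hydride, warming; one equivalent is taken up by the hydroxyl group) should place zirconium on the less hindered methyl-bearing carbon C7, and iodinolysis with retention gives the E iodide with iodine trans to C9; any C8-iodo regioisomer is to be removed by chromatography here.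

Step 6
Reactants: 10 (2E,6E)-7-iodo-3-methylocta-2,6-dien-1-ol
Product: 11 (2E,6E)-7-iodo-3-methylocta-2,6-dienal
Conditions: MnO2 (20 equiv), CH2Cl2, rt
Reagents that add atoms: none
Why: MnO2 oxidation is selective for the allylic alcohol and neutral, so the E enal should form without isomerisation and with the alkenyl iodide intact.

Step 7
Reactants: 12 (4R)-4-benzyl-3-propanoyl-1,3-oxazolidin-2-one
Product: 14 (4R)-4-benzyl-3-[(2S)-2-methylpent-4-enoyl]-1,3-oxazolidin-2-one, via sodium enolate 13 (not isolated)
Conditions: NaN(SiMe3)2 (1.1 equiv), THF, −78 °C; allyl iodide (3 equiv), −78 to −45 °C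
Reagents that add atoms: allyl iodide (C=CCI)
Why: Auxiliary-controlled enolate alkylation, in which the chelated Z-enolate is allylated on the face opposite the benzyl group of the (R)-oxazolidinone, sets the future C15 stereocentre as (S).

Step 8
Reactants: 14 (4R)-4-benzyl-3-[(2S)-2-methylpent-4-enoyl]-1,3-oxazolidin-2-one
Product: 15 (2S)-2-methylpent-4-en-1-ol
Conditions: LiBH4 (1.5 equiv), H2O (1.5 equiv), Et2O, 0 °C; volatile product, concentrated cold
Reagents that add atoms: none
Why: Reductive cleavage of the exocyclic imide carbonyl with LiBH4 gives the primary alcohol without epimerising the α-stereocentre and releases the auxiliary.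

Step 9
Reactants: 15 (2S)-2-methylpent-4-en-1-ol
Product: 16 5-{[(2S)-2-methylpent-4-en-1-yl]sulfanyl}-1-phenyl-1H-tetrazole
Conditions: 1-phenyl-1H-tetrazole-5-thiol (1.2 equiv), PPh3 (1.2 equiv), DIAD (1.2 equiv), THF, 0 °C to rt
Reagents that add atoms: 1-phenyl-1H-tetrazole-5-thiol (Sc1nnnn1-c1ccccc1)
Why: Mitsunobu thioetherification of the primary alcohol by the acidic tetrazole thiol is an SN2 displacement at the future C14, one carbon away from the stereocentre.

Step 10
Reactants: 16 5-{[(2S)-2-methylpent-4-en-1-yl]sulfanyl}-1-phenyl-1H-tetrazole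
Product: 17 5-{[(2S)-2-methylpent-4-en-1-yl]sulfonyl}-1-phenyl-1H-tetrazole
Conditions: (NH4)6Mo7O24·4H2O (10 mol %), 30% aq. H2O2 (10 equiv), EtOH, 0 °C to rt
Reagents that add atoms: hydrogen peroxide (OO)
Why: H2O2 activated by catalytic (NH4)6Mo7O24·4H2O oxidises the sulfide through the sulfoxide to the sulfone without epoxidising an unactivated terminal alkene, and doing this before the furan is attached keeps the oxidant away from that ring.

Step 11
Reactants: 17 5-{[(2S)-2-methylpent-4-en-1-yl]sulfonyl}-1-phenyl-1H-tetrazole; 18 3-bromofuran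
Product: 20 5-{[(2S)-5-(furan-3-yl)-2-methylpentyl]sulfonyl}-1-phenyl-1H-tetrazole, via alkylborane 19 (not isolated)
Conditions: 9-BBN (1.3 equiv), THF, 0 °C to rt; then 18 (1.5 equiv), PdCl2(dppf)·CH2Cl2 (5 mol %), AsPh3 (5 mol %), Cs2CO3 (2 equiv), DMF/H2O, 50 °C
Reagents that add atoms: none
Why: Anti-Markovnikov hydroboration of the terminal alkene with 9-BBN and B-alkyl Suzuki–Miyaura coupling with the bromofuran at zerovalent palladium form the C18–furan bond, the carbonate base and moderate temperature being chosen so that the sulfonyl tetrazole is not attacked and C15 is not involved.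

Step 12
Reactants: 20 5-{[(2S)-5-(furan-3-yl)-2-methylpentyl]sulfonyl}-1-phenyl-1H-tetrazole; 11 (2E,6E)-7-iodo-3-methylocta-2,6-dienal
Product: 22 3-[(4S,5E,7E,11E)-12-iodo-4,8-dimethyltrideca-5,7,11-trien-1-yl]furan, via potassium sulfonyl carbanion 21 (not isolated)
Conditions: 20 (1.2 equiv), KN(SiMe3)2 (1.25 equiv), DME, −60 °C; then 11 (1.0 equiv), −60 °C to rt
Reagents that add atoms: none
Why: Julia–Kocienski olefination (1,2-addition to the enal, Smiles rearrangement, loss of SO2 and tetrazololate) of an unstabilised alkyl PT sulfone with a potassium base in DME should favour the E C13=C14 olefin, while C15 lies β to the carbanion and is not epimerised and the alkenyl iodide tolerates the base at low temperature.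

Step 13
Reactants: 23 (R)-malic acid
Product: 24 2-[(4R)-2,2-dimethyl-5-oxo-1,3-dioxolan-4-yl]acetic acid
Conditions: 2,2-dimethoxypropane (excess), TsOH·H2O (cat.), rt
Reagents that add atoms: 2,2-dimethoxypropane (COC(C)(C)OC)
Why: Acid-catalysed transketalisation closes the five-membered dioxolanone from the α-hydroxy acid unit in preference to the six-membered alternative, which leaves the β-carboxyl free and the stereocentre untouched.

Step 14
Reactants: 24 2-[(4R)-2,2-dimethyl-5-oxo-1,3-dioxolan-4-yl]acetic acid
Product: 25 1,3-dioxoisoindolin-2-yl 2-[(4R)-2,2-dimethyl-5-oxo-1,3-dioxolan-4-yl]acetate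
Conditions: N-hydroxyphthalimide (1.05 equiv), DIC (1.1 equiv), DMAP (5 mol %), CH2Cl2, rt
Reagents that add atoms: N-hydroxyphthalimide (ON1C(=O)c2ccccc2C1=O)
Why: Carbodiimide (Steglich-type) esterification of the free carboxyl gives the redox-active ester under neutral conditions that leave the dioxolanone intact.

Step 15
Reactants: 25 1,3-dioxoisoindolin-2-yl 2-[(4R)-2,2-dimethyl-5-oxo-1,3-dioxolan-4-yl]acetate; 22 3-[(4S,5E,7E,11E)-12-iodo-4,8-dimethyltrideca-5,7,11-trien-1-yl]furan
Product: 26 (5R)-5-[(2E,6E,8E,10S)-13-(furan-3-yl)-2,6,10-trimethyltrideca-2,6,8-trien-1-yl]-2,2-dimethyl-1,3-dioxolan-4-one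
Conditions: 22 (1 equiv), 25 (2.5 equiv), NiCl2·glyme (20 mol %), 2,2'-bipyridine (20 mol %), AgNO3 (0.3 equiv), LiCl, DMF, Mg anode/reticulated vitreous carbon cathode, undivided cell, constant current, rt, Ar
Reagents that add atoms: none
Why: Cathodic reduction turns the NiCl2·glyme/2,2'-bipyridine precatalyst into low-valent nickel, which inserts into the C7–I bond of 22 with retention of the E geometry, while one-electron reduction of 25 expels CO2 and phthalimide anion and leaves the primary C6 radical. The radical is captured by the divalent alkenylnickel species and the resulting trivalent nickel reductively eliminates the C6–C7 bond; the magnesium anode supplies the electrons and the silver deposit formed from AgNO3 on the cathode keeps ester reduction and catalyst turnover in step. The closest known reaction type is the nickel/bipyridine reductive cross-electrophile coupling of N-hydroxyphthalimide esters with alkenyl halides; no ring closes and no stereocentre is created. C5 keeps the malic acid configuration because the radical sits at C6, one carbon away, and the cyclic acetonide ties up the C5 oxygen so that β-alkoxide elimination from the alkylnickel intermediate is disfavoured. The step needs capture of the radical at nickel to outrun its addition to the C11–C14 diene or the furan, which is secured by substitution at both diene termini and by using 25 in excess under slow, current-controlled radical generation; the C7=C8 geometry is held by stereoretentive oxidative addition and reductive elimination.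

Step 16
Reactants: 26 (5R)-5-[(2E,6E,8E,10S)-13-(furan-3-yl)-2,6,10-trimethyltrideca-2,6,8-trien-1-yl]-2,2-dimethyl-1,3-dioxolan-4-one
Product: 27 methyl (2R,4E,8E,10E,12S)-15-(furan-3-yl)-2-hydroxy-4,8,12-trimethylpentadeca-4,8,10-trienoate
Conditions: K2CO3 (0.2 equiv), MeOH, 0 °C
Reagents that add atoms: methanol (CO)
Why: Base-catalysed methanolysis (transesterification) of the activated dioxolanone carbonyl releases acetone from the resulting hemiketal and should give the α-hydroxy methyl ester without epimerising C5.

Step 17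
Reactants: 27 methyl (2R,4E,8E,10E,12S)-15-(furan-3-yl)-2-hydroxy-4,8,12-trimethylpentadeca-4,8,10-trienoate
Product: 28 methyl (2R,4E,8E,10E,12S)-15-(furan-3-yl)-4,8,12-trimethyl-2-(propanoyloxy)pentadeca-4,8,10-trienoate
Conditions: propionic anhydride (1.5 equiv), Et3N (2 equiv), DMAP (10 mol %), CH2Cl2, 0 °C to rt
Reagents that add atoms: propionic anhydride (CCC(=O)OC(=O)CC)
Why: DMAP-catalysed O-acylation of the secondary alcohol installs the three carbons that become C2, C3 and the C3 methyl group.

Step 18
Reactants: 28 methyl (2R,4E,8E,10E,12S)-15-(furan-3-yl)-4,8,12-trimethyl-2-(propanoyloxy)pentadeca-4,8,10-trienoate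
Product: 29 (5R)-5-[(2E,6E,8E,10S)-13-(furan-3-yl)-2,6,10-trimethyltrideca-2,6,8-trien-1-yl]-4-hydroxy-3-methylfuran-2(5H)-one
Conditions: LiN(SiMe3)2 (2.5 equiv), THF, −78 to 0 °C; then cold 1 M HCl
Reagents that add atoms: none
Why: Dieckmann (intramolecular Claisen) condensation, in which the lithium enolate of the propionate attacks the methyl ester carbon C4 in a 5-exo-trig closure of the C3–C4 bond, gives the tetronic acid ring, and the extra base stores the product as its stabilised tetronate so that C5 is not enolised before acidification.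

**Compound list**

1 | geranyl acetate, (2E)-3,7-dimethylocta-2,6-dien-1-yl acetate | CC(C)=CCC/C(C)=C/COC(C)=O | starting material
2 | (2E)-5-(3,3-dimethyloxiran-2-yl)-3-methylpent-2-en-1-yl acetate (racemic at the oxirane carbon) | CC1(C)OC1CC/C(C)=C/COC(C)=O | intermediate
3 | (2E)-6,7-dihydroxy-3,7-dimethyloct-2-en-1-yl acetate (racemic diol) | CC(C)(O)C(O)CC/C(C)=C/COC(C)=O | intermediate (not isolated)
4 | (2E)-3-methyl-6-oxohex-2-en-1-yl acetate | O=CCC/C(C)=C/COC(C)=O | intermediate
5 | (2E)-3-methylhept-2-en-6-yn-1-yl acetate | C#CCC/C(C)=C/COC(C)=O | intermediate (not isolated)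
6 | (2E)-3-methylhept-2-en-6-yn-1-ol | C#CCC/C(C)=C/CO | intermediate
7 | dilithium alkoxide–acetylide of 6 | [Li]C#CCC/C(C)=C/CO[Li] | intermediate (not isolated)
8 | (2E)-3-methyloct-2-en-6-yn-1-ol | CC#CCC/C(C)=C/CO | intermediate
9 | E-alkenyl-ZrCp2Cl species (Zr on C7, trans to C9; hydroxyl as its ZrCp2Cl alkoxide) | Cl[Zr](C1C=CC=C1)(C1C=CC=C1)/C(C)=C/CC/C(C)=C/CO[Zr](Cl)(C1C=CC=C1)C1C=CC=C1 | intermediate (not isolated)
10 | (2E,6E)-7-iodo-3-methylocta-2,6-dien-1-ol | I/C(C)=C/CC/C(C)=C/CO | intermediate
11 | (2E,6E)-7-iodo-3-methylocta-2,6-dienal | I/C(C)=C/CC/C(C)=C/C=O | intermediate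
12 | (4R)-4-benzyl-3-propanoyl-1,3-oxazolidin-2-one | CCC(=O)N1C(=O)OC[C@H]1Cc1ccccc1 | starting material
13 | sodium (Z)-enolate of 12 | C/C=C(\O[Na])N1C(=O)OC[C@H]1Cc1ccccc1 | intermediate (not isolated)
14 | (4R)-4-benzyl-3-[(2S)-2-methylpent-4-enoyl]-1,3-oxazolidin-2-one | C=CC[C@H](C)C(=O)N1C(=O)OC[C@H]1Cc1ccccc1 | intermediate
15 | (2S)-2-methylpent-4-en-1-ol | C=CC[C@H](C)CO | intermediate
16 | 5-{[(2S)-2-methylpent-4-en-1-yl]sulfanyl}-1-phenyl-1H-tetrazole | C=CC[C@H](C)CSc1nnnn1-c1ccccc1 | intermediate
17 | 5-{[(2S)-2-methylpent-4-en-1-yl]sulfonyl}-1-phenyl-1H-tetrazole | C=CC[C@H](C)CS(=O)(=O)c1nnnn1-c1ccccc1 | intermediate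
18 | 3-bromofuran | Brc1ccoc1 | starting material
19 | 9-[(4S)-4-methyl-5-(1-phenyl-1H-tetrazol-5-ylsulfonyl)pentyl]-9-borabicyclo[3.3.1]nonane | O=S(=O)(C[C@@H](C)CCCB1C2CCCC1CCC2)c1nnnn1-c1ccccc1 | intermediate (not isolated)
20 | 5-{[(2S)-5-(furan-3-yl)-2-methylpentyl]sulfonyl}-1-phenyl-1H-tetrazole | O=S(=O)(C[C@@H](C)CCCc1ccoc1)c1nnnn1-c1ccccc1 | intermediate
21 | potassium α-sulfonyl carbanion of 20 | [K]C([C@@H](C)CCCc1ccoc1)S(=O)(=O)c1nnnn1-c1ccccc1 | intermediate (not isolated)
22 | 3-[(4S,5E,7E,11E)-12-iodo-4,8-dimethyltrideca-5,7,11-trien-1-yl]furan | I/C(C)=C/CC/C(C)=C/C=C/[C@@H](C)CCCc1ccoc1 | intermediate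
23 | (R)-malic acid | O[C@H](CC(O)=O)C(O)=O | starting material
24 | 2-[(4R)-2,2-dimethyl-5-oxo-1,3-dioxolan-4-yl]acetic acid | CC1(C)O[C@H](CC(=O)O)C(=O)O1 | intermediate
25 | 1,3-dioxoisoindolin-2-yl 2-[(4R)-2,2-dimethyl-5-oxo-1,3-dioxolan-4-yl]acetate | CC1(C)O[C@H](CC(=O)ON2C(=O)c3ccccc3C2=O)C(=O)O1 | intermediate
26 | (5R)-5-[(2E,6E,8E,10S)-13-(furan-3-yl)-2,6,10-trimethyltrideca-2,6,8-trien-1-yl]-2,2-dimethyl-1,3-dioxolan-4-one | CC1(C)O[C@H](C/C(C)=C/CC/C(C)=C/C=C/[C@@H](C)CCCc2ccoc2)C(=O)O1 | intermediate
27 | methyl (2R,4E,8E,10E,12S)-15-(furan-3-yl)-2-hydroxy-4,8,12-trimethylpentadeca-4,8,10-trienoate | COC(=O)[C@H](O)C/C(C)=C/CC/C(C)=C/C=C/[C@@H](C)CCCc1ccoc1 | intermediate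
28 | methyl (2R,4E,8E,10E,12S)-15-(furan-3-yl)-4,8,12-trimethyl-2-(propanoyloxy)pentadeca-4,8,10-trienoate | COC(=O)[C@H](OC(=O)CC)C/C(C)=C/CC/C(C)=C/C=C/[C@@H](C)CCCc1ccoc1 | intermediate
29 | (5R)-5-[(2E,6E,8E,10S)-13-(furan-3-yl)-2,6,10-trimethyltrideca-2,6,8-trien-1-yl]-4-hydroxy-3-methylfuran-2(5H)-one | CC1=C(O)[C@@H](C/C(C)=C/CC/C(C)=C/C=C/[C@@H](C)CCCc2ccoc2)OC1=O | target

**Step count**

Total: 18 steps. Longest linear sequence: 11 steps (steps 1–6, 12, 15–18).

**Steps most likely to fail**

Step 15. The C6 radical may be lost before nickel captures it, by reduction to the methyl compound, dimerisation or addition to the conjugated diene. The alkenyl iodide may be hydrodehalogenated or homocoupled at the cathode, and β-alkoxide elimination at nickel could open the dioxolanone. The fallback forms the same C6–C7 bond by polar chemistry and sets out from 22. Iodine–lithium exchange (t-BuLi, Et2O, −78 °C) should give, with retention of geometry, the alkenyllithium F1. Transmetalation with MgBr2·OEt2 gives the alkenylmagnesium bromide F2. Under CuI catalysis (THF, −40 °C) F2 opens commercial methyl (2R)-oxirane-2-carboxylate at its terminal carbon in an SN2 epoxide opening. The glycidate stereocentre is not touched and becomes C5 with the (R) configuration. The product is hydroxy ester 27, where the fallback rejoins the route, bypassing 26 and step 16.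

Step 11. The aqueous base may attack the sulfonyl tetrazole by ipso substitution, or oxidative addition of the electron-rich bromofuran may be slow enough for the alkylborane to be lost by protodeboronation. The fallback reverses the order of furan attachment and sulfur oxidation and sets out from 15. Hydroboration of the free alcohol with 9-BBN (2.2 equiv) gives the O,C-bis-borylated species F3. Coupling of F3 with 18 (PdCl2(dppf)·CH2Cl2, aq. NaOH, THF, 60 °C) gives (2S)-5-(furan-3-yl)-2-methylpentan-1-ol F4. Mitsunobu thioetherification with 1-phenyl-1H-tetrazole-5-thiol gives the sulfide F5. Oxidation with (NH4)6Mo7O24·4H2O/H2O2 at 0 °C, the sulfide reacting faster than the 3-alkylfuran, returns to the route at 20.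

Step 12. E selectivity at C13=C14 may erode in the addition/Smiles/elimination sequence, and the sulfonyl carbanion may deprotonate the β,β-disubstituted enal at its γ-position instead of adding. The fallback reverses the polarity of the olefination and sets out from 10 and from alcohol F4 (reached from 15 as described above). Alcohol 10 is converted (CBr4, PPh3, CH2Cl2, 0 °C) into the allylic bromide F6 and then (PBu3, MeCN, rt) into the tributylphosphonium bromide F7. Alcohol F4 is oxidised (Dess–Martin periodinane, NaHCO3, CH2Cl2) to (2S)-5-(furan-3-yl)-2-methylpentanal F8, used at once to avoid α-epimerisation. Deprotonation of F7 (KOtBu, THF, −78 °C) gives the allylic ylide F9. Its Wittig reaction with F8 is E-selective because allylic trialkylphosphonium ylides react under thermodynamic control, and it rejoins the route at 22.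

**Further compounds**

F1 | step 15 | alkenyllithium from 22 (Li in place of I, geometry retained) | [Li]/C(C)=C/CC/C(C)=C/C=C/[C@@H](C)CCCc1ccoc1
F2 | step 15 | alkenylmagnesium bromide from F1 | Br[Mg]/C(C)=C/CC/C(C)=C/C=C/[C@@H](C)CCCc1ccoc1
F3 | step 11 | O,C-bis(9-borabicyclo[3.3.1]nonan-9-yl) derivative of 15 | B1(OC[C@@H](C)CCCB2C3CCCC2CCC3)C2CCCC1CCC2
F4 | step 11 | (2S)-5-(furan-3-yl)-2-methylpentan-1-ol | OC[C@@H](C)CCCc1ccoc1
F5 | step 11 | 5-{[(2S)-5-(furan-3-yl)-2-methylpentyl]sulfanyl}-1-phenyl-1H-tetrazole | S(C[C@@H](C)CCCc1ccoc1)c1nnnn1-c1ccccc1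
F6 | step 12 | (2E,6E)-1-bromo-7-iodo-3-methylocta-2,6-diene | I/C(C)=C/CC/C(C)=C/CBr
F7 | step 12 | tributyl[(2E,6E)-7-iodo-3-methylocta-2,6-dien-1-yl]phosphonium bromide | I/C(C)=C/CC/C(C)=C/C[P+](CCCC)(CCCC)CCCC.[Br-]
F8 | step 12 | (2S)-5-(furan-3-yl)-2-methylpentanal | O=C[C@@H](C)CCCc1ccoc1
F9 | step 12 | allylic tributylphosphonium ylide from F7 | I/C(C)=C/CC/C(C)=C/C=P(CCCC)(CCCC)CCCC
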